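## Analysis of the target

The target is a linear quaterphenyl of four phloroglucinol rings, A-B-C-D, joined by three aryl-aryl bonds and carrying twelve free hydroxyl groups and one bromine. Rings A and D are 2,4,6-trihydroxyphenyl groups bound through C-1. Ring B carries ring A at C-1' and ring C at C-3' and keeps one hydrogen at C-5'; ring C is fully substituted, with ring B at C-1'', ring D at C-3'' and bromine at C-5''. Each biaryl bond is flanked by four oxygen-bearing carbons, so all three are tetra-ortho-substituted. There is no stereocentre. The A-B and C-D axes are not stereogenic because rings A and D are symmetric; the B-C axis is stereogenic in principle and the target structure leaves it unspecified. The free dodecaphenol is electron-rich, air-sensitive and very polar, and its C-Br bond sits on a ring that can lose or shuffle bromine under strong acid. The phenols therefore stay masked until the end, and the bromine has to be placed while few positions compete. The strategy rests on the terminal rings. In ring A the attachment carbon C-1 lies between the carbinol carbons C-2 and C-6, which is the carbon pattern of an arylmalonate. The remaining C-3/C-4(OH)/C-5 segment is a three-carbon ketone unit. Rings A and D can therefore be grown onto a B-C biaryl instead of being coupled to it.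

## Retrosynthetic reasoning

10 to 9. The six O-methyl bonds on rings B and C are cut last. In 9 the hydroxyls of rings A and D are already free, so only the core ethers remain. Keeping the core as methyl ethers until the end keeps every earlier intermediate stable to base and to chromatography. The forward step has to cleave six hindered aryl methyl ethers without touching the C-Br bond.

9 to 7 (through 8). The four hydrogens at C-3 and C-5 of ring A and at C-3''' and C-5''' of ring D are replaced retrosynthetically by methoxycarbonyl groups. These esters are not protecting groups. They make both methylene carbons of ketodiester 6 nucleophilic under mild alkoxide conditions. They are traceless because acids of type 8, with a carboxyl group between two phenolic hydroxyls, decarboxylate on gentle warming.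

7 to 5 and two molecules of 6. In ring A the bonds C-2/C-3 and C-6/C-5 are cut, and the corresponding two bonds in ring D, four C-C bonds in all. The cut is made here and not at the A-B and C-D biaryl bonds, because those would require two tetra-ortho-substituted couplings on a substrate that already carries bromine. In 5 the future biaryl bonds already exist as aryl-C(sp3) bonds, so the hindered connections need not be made by coupling. The forward reaction has to acylate each methylene carbon of 6 with one ester of an arylmalonate unit of 5, twice per ring, and end in the aromatic triol.

5 to 4. The C-Br bond is cut. Bromination is placed at this stage because 4 is C2-symmetric and has only two ring C-H positions, which are equivalent; any monobromide has the required constitution. Bromination before the malonates are in place (on 2) would leave three non-equivalent C-H positions for the carbon-carbon bond formation, and the one that must react on the bromo ring would be the least reactive. Bromination after ring construction or after deprotection would expose more nucleophilic sites. What remains to control is only the number of bromines.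

4 to 2 and two molecules of 3. The two aryl-C(malonate) bonds are cut. The forward reaction is a metal-carbenoid substitution of an aromatic C-H bond, once on each ring of 2. The first substitution slows the ring it enters, which directs the second to the other ring.

2 to two molecules of 1. The B-C bond is cut. The two halves are identical, so the forward reaction is a dehydrogenative dimerisation of 1, the only aryl-aryl bond of the route that is made by coupling.

## Alternatives that were turned down

Alternative 1: Both central rings are disconnected. Rings B and C of the bromine-free symmetric quaterphenyl diphenol A1 are each opened into 3-ethoxy-4-(2,4,6-trimethoxyphenyl)cyclobut-2-en-1-one A2 and one triple bond of 1,4-diethoxybuta-1,3-diyne A3. In the forward key step two molecules of A2 are heated with A3. Each A2 opens to a vinylketene and adds across one ynol ether triple bond; the vinylcyclobutenone so formed opens again and closes by 6-pi electrocyclisation to a phenol (Danheiser benzannulation), twice.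
- For it: the regiochemistry follows from the polarity of the ynol ether and the conditions are neutral. Rings A and D arrive on the sp3 carbon of A2 and the B-C bond is already present in A3, so no hindered arenes are coupled. On predictability of the bond-forming events it is at least as strong as the chosen route, whose condensation has no precedent on hindered arylmalonates.
- Against it: A1 has no bromine, and rings B and C are identical. Four further open positions sit on the trimethoxyphenyl end rings, so the late monobromination faces six competing sites. A3 is a doubly oxygenated conjugated diyne that must survive the temperature at which A2 opens. The second annulation has to occur at an alkyne that already bears a fully ortho-substituted aryl group. A2 and A3 each need several steps.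
- Comparison: the chosen route brominates where the position is not in question, uses cheap reagents and needs six steps.

Alternative 2: All three biaryl bonds are disconnected at once. The triply acetal-bridged bromoquaterphenyl A4 is traced back to the open-chain tris(formaldehyde acetal) A5, in which the four rings are linked only through O-CH2-O bridges. In the forward key step A5 is oxidised at a boron-doped diamond anode in a fluorinated alcohol. Each arene radical cation is trapped by the neighbouring ring ortho to the acetal oxygens, so that three C-C bonds form and three dibenzodioxepine rings close.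
- For it: the bromine comes in with a monomer, so no statistical bromination is needed. On this point the alternative is stronger than the chosen route, which accepts a statistical monobromination in step 3. The step is metal-free, and the regiochemical options on ring B converge after global deprotection.
- Against it: each bridged biaryl is flatter and more easily oxidised than A5, so over-oxidation and intermolecular coupling grow as the cascade proceeds. The bromo ring is the poorest donor and must couple twice. Three seven-membered rings on adjacent axes add strain. A5 needs three unsymmetrical diaryl acetal links made one after another from differently protected phenols.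
- Comparison: the chosen route has one oxidative coupling, on compound 1, where low conversion costs little, and makes the other aryl-aryl connections by two-electron carbonyl chemistry.

Alternative 3: The A-B and C-D bonds are disconnected. The doubly silicon-bridged bromoquaterphenyl octamethyl ether A6 is opened to the bis(silylene ether) A7, a brominated B-C biaryl diol tied through two di-tert-butylsilylene groups to two iodinated dimethoxyphenols. In the forward key step zerovalent palladium, formed from Pd(OAc)2 and a trialkylphosphine, adds into each C-I bond. A pivalate-assisted metalation of the tethered core C-H and reductive elimination follow, and two seven-membered rings close.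
- For it: tethered C-H arylation to 2,2'-biphenols is an established substrate class, so on precedent for the key bond formation this alternative is stronger than the chosen route. The tether fixes the site.
- Against it: A7 holds two C-I bonds and one C-Br bond, which the catalyst must tell apart. Both metalation sites lie between two oxygen substituents, and the new bonds are tetra-ortho-substituted. The core must present exactly two free phenols among six oxygens together with the bromine; that needs a desymmetrised, selectively protected biaryl and still a statistical bromination. Two hindered unsymmetrical Si-O links have to be made stepwise.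
- Comparison: the chosen route has no transition metal in the flask once bromine is installed, needs no differentiation of the core oxygens, and forms no tetra-ortho-substituted biaryl bond except by dimerising 1.

Key step: step 4

Assumption: the B-C axis is stereogenic in principle; since the target is drawn without an axial descriptor, compounds 4, 5, 7, 8, 9 and 10 are taken as racemates about that axis.

## Route

Step 1
Reactants: 1 (1,3,5-trimethoxybenzene), two molecules
Product: 2 hexamethoxybiphenyl (2,2',4,4',6,6'-hexamethoxy-1,1'-biphenyl)
Conditions: FeCl3 (1.1 equiv), CH2Cl2, 0 °C to rt, stopped before full conversion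
Reagents that add atoms: none
Why: Scholl-type dehydrogenative homocoupling: trivalent iron oxidises 1 to a radical cation, which is attacked by a second molecule of 1 at one of its three equivalent ring carbons; the strongly twisted biaryl 2 gains little conjugation and should survive if the reaction is stopped short of full conversion, with unreacted 1 recovered.

Step 2
Reactants: 2 (hexamethoxybiphenyl); 3 (dimethyl 2-diazomalonate), two equivalents
Product: 4 symmetric bis(malonate) (tetramethyl 2,2'-(2,2',4,4',6,6'-hexamethoxy-[1,1'-biphenyl]-3,3'-diyl)dimalonate)
Conditions: Rh2(OAc)4 (2 mol %), PhCF3, 80 °C, 3 (2.3 equiv) added slowly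
Reagents that add atoms: none
Why: Rhodium-carbenoid aromatic substitution (formal C-H insertion) with an acceptor/acceptor diazo compound: the electrophilic carbenoid attacks a ring carbon between two methoxy groups and a proton shift restores the arene; after the first substitution that ring is slowed, because its C-2 methoxy group is twisted out of conjugation and the last C-H is shielded, so the second malonate should enter the other ring and give the C2-symmetric 3,3'-isomer.

Step 3
Reactants: 4 (symmetric bis(malonate))
Product: 5 bromo bis(malonate) (tetramethyl 2,2'-(5-bromo-2,2',4,4',6,6'-hexamethoxy-[1,1'-biphenyl]-3,3'-diyl)dimalonate)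
Conditions: NBS (0.95 equiv), MeCN, -20 to 0 °C, dark
Reagents that add atoms: N-bromosuccinimide, O=C1CCC(=O)N1Br
Why: Electrophilic aromatic bromination: the two remaining ring C-H positions of 4 are equivalent, so only one monobromide can form; a slight deficit of reagent at low temperature without base or light should keep the second ring bromination and attack at the malonate C-H down, and unreacted 4 is recycled.

Step 4
Reactants: 5 (bromo bis(malonate)); 6 (dimethyl 3-oxopentanedioate), two equivalents
Product: 7 quaterphenyl tetraester (tetramethyl 5''-bromo-2,2''',4,4''',6,6'''-hexahydroxy-2',2'',4',4'',6',6''-hexamethoxy-[1,1':3',1'':3'',1'''-quaterphenyl]-3,3''',5,5'''-tetracarboxylate)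
Conditions: 6 (2.5 equiv), NaOMe (5.5 equiv), MeOH/toluene, rt; then MeOH distilled off, 110 °C; 1 M HCl, 0 °C
Reagents that add atoms: none
Why: Proposed new method: the closest known reaction is the sodium alkoxide condensation of dialkyl malonates with dialkyl 3-oxopentanedioates to 2,4,6-trihydroxyisophthalates, which has not been shown for malonates bearing a di-ortho-substituted aryl group, nor twice in one molecule. The sodium enolate of 6 attacks one ester carbonyl of an arylmalonate unit of 5 in an intermolecular Claisen acylation with loss of methoxide and gives an acidic tricarbonyl intermediate. The second ester-stabilised carbanion of the same ketodiester unit then attacks the remaining malonate ester; loss of a second methoxide and enolisation give the aromatic triol, held as its sodium phenoxide. Rings A and D each close in a 6-(enolendo)-exo-trig Dieckmann-type mode, with the nucleophilic enolate C=C inside the forming ring and the ester C=O outside it. No stereocentre is formed. The step needs cross-condensation to outrun self-condensation of 6 and C-acylation to outrun O-acylation to a pyranone; all Claisen and lactone adducts are reversible under methoxide whereas the aromatic phenoxide is not, and the ester on each nucleophilic carbon keeps that carbon acidic, so the equilibria should drain to the arene. Distilling off methanol drives both acylations and limits methoxide-induced loss of a methoxycarbonyl group from 5; the aryl bromide and the six aryl methyl ethers are inert to methoxide.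

Step 5
Reactants: 7 (quaterphenyl tetraester)
Product: 9 hexamethyl ether hexaol (5''-bromo-2',2'',4',4'',6',6''-hexamethoxy-[1,1':3',1'':3'',1'''-quaterphenyl]-2,2''',4,4''',6,6'''-hexol), via tetracarboxylic acid 8 (not isolated)
Conditions: KOH (4 M aq), MeOH, reflux, Ar; then HCl to pH 2, 60 °C
Reagents that add atoms: none
Why: Ester saponification followed by decarboxylation of hydroxybenzoic acids flanked by two phenolic hydroxyls, which lose CO2 on mild warming through their keto tautomers as beta-keto acids; exclusion of air protects the polyphenoxides, and the aryl bromide and the methyl ethers are inert to aqueous hydroxide.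

Step 6
Reactants: 9 (hexamethyl ether hexaol)
Product: 10 target (5''-bromo-[1,1':3',1'':3'',1'''-quaterphenyl]-2,2',2'',2''',4,4',4'',4''',6,6',6'',6'''-dodecol)
Conditions: BBr3 (20 equiv), CH2Cl2, -78 °C to rt; then H2O/MeOH, 0 °C; reversed-phase purification under Ar
Reagents that add atoms: none
Why: Lewis-acid cleavage of aryl methyl ethers: each ether oxygen binds boron and bromide attacks the methyl group in an SN2 step; a large excess is needed because the six free phenols are first converted to aryl borates, which also lowers the electron density of the rings and should protect them and the C-Br bond from protonation until the cold aqueous quench.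

## Compound list

1 | 1,3,5-trimethoxybenzene | COc1cc(OC)cc(OC)c1 | starting material
2 | 2,2',4,4',6,6'-hexamethoxy-1,1'-biphenyl | COc1cc(OC)c(-c2c(OC)cc(OC)cc2OC)c(OC)c1 | intermediate
3 | dimethyl 2-diazomalonate | COC(=O)C(=[N+]=[N-])C(=O)OC | starting material
4 | tetramethyl 2,2'-(2,2',4,4',6,6'-hexamethoxy-[1,1'-biphenyl]-3,3'-diyl)dimalonate | COC(=O)C(C(=O)OC)c1c(OC)cc(OC)c(-c2c(OC)cc(OC)c(C(C(=O)OC)C(=O)OC)c2OC)c1OC | intermediate
5 | tetramethyl 2,2'-(5-bromo-2,2',4,4',6,6'-hexamethoxy-[1,1'-biphenyl]-3,3'-diyl)dimalonate | COC(=O)C(C(=O)OC)c1c(OC)cc(OC)c(-c2c(OC)c(Br)c(OC)c(C(C(=O)OC)C(=O)OC)c2OC)c1OC | intermediate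
6 | dimethyl 3-oxopentanedioate | COC(=O)CC(=O)CC(=O)OC | starting material
7 | tetramethyl 5''-bromo-2,2''',4,4''',6,6'''-hexahydroxy-2',2'',4',4'',6',6''-hexamethoxy-[1,1':3',1'':3'',1'''-quaterphenyl]-3,3''',5,5'''-tetracarboxylate | COC(=O)c1c(O)c(C(=O)OC)c(O)c(-c2c(OC)cc(OC)c(-c3c(OC)c(Br)c(OC)c(-c4c(O)c(C(=O)OC)c(O)c(C(=O)OC)c4O)c3OC)c2OC)c1O | intermediate
8 | 5''-bromo-2,2''',4,4''',6,6'''-hexahydroxy-2',2'',4',4'',6',6''-hexamethoxy-[1,1':3',1'':3'',1'''-quaterphenyl]-3,3''',5,5'''-tetracarboxylic acid | OC(=O)c1c(O)c(C(=O)O)c(O)c(-c2c(OC)cc(OC)c(-c3c(OC)c(Br)c(OC)c(-c4c(O)c(C(=O)O)c(O)c(C(=O)O)c4O)c3OC)c2OC)c1O | intermediate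
9 | 5''-bromo-2',2'',4',4'',6',6''-hexamethoxy-[1,1':3',1'':3'',1'''-quaterphenyl]-2,2''',4,4''',6,6'''-hexol | Oc1cc(O)c(-c2c(OC)cc(OC)c(-c3c(OC)c(Br)c(OC)c(-c4c(O)cc(O)cc4O)c3OC)c2OC)c(O)c1 | intermediate
10 | 5''-bromo-[1,1':3',1'':3'',1'''-quaterphenyl]-2,2',2'',2''',4,4',4'',4''',6,6',6'',6'''-dodecol | Oc1cc(O)c(-c2c(O)cc(O)c(-c3c(O)c(Br)c(O)c(-c4c(O)cc(O)cc4O)c3O)c2O)c(O)c1 | target

## Step count and least certain steps

Total steps: 6. Longest linear sequence: 6 (1, 2, 4, 5, 7, 9, 10); 3 and 6 are purchased.

Step 4 (key step).
- What may go wrong: acylation at the hindered malonate esters may be too slow. Self-condensation of 6, deprotonation of the malonate C-H (which switches off its electrophilicity), methoxide-induced loss of a methoxycarbonyl group or ring closure through oxygen may then take over. One terminal ring may also close while the second does not.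
- Fallback (known chemistry, cross-coupling instead of annulation): it sets out from 2 and returns at 10. Compound 2 is iodinated twice with N-iodosuccinimide (MeCN, catalytic CF3CO2H) to 3,3'-diiodo-2,2',4,4',6,6'-hexamethoxy-1,1'-biphenyl F1; the ring iodinated first is slowed for the same reason as in step 2. One equivalent of NBS then gives 5-bromo-3,3'-diiodo-2,2',4,4',6,6'-hexamethoxy-1,1'-biphenyl F2. Separately, 1 is lithiated at C-2 with n-BuLi in THF to 2,4,6-trimethoxyphenyllithium F3 and transmetalated with ZnCl2 to (2,4,6-trimethoxyphenyl)zinc chloride F4. A twofold Negishi coupling of F2 with F4 (Pd2(dba)3, RuPhos, THF/NMP, 50 °C) relies on the faster oxidative addition of zerovalent palladium into C-I than into C-Br and gives 5''-bromo-2,2',2'',2''',4,4',4'',4''',6,6',6'',6'''-dodecamethoxy-1,1':3',1'':3'',1'''-quaterphenyl F5. BBr3 then cleaves all twelve methyl ethers to give 10.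

Step 2.
- What may go wrong: the second carbenoid substitution may go to the ring that is already substituted, or a third substitution may follow. Carbene dimerisation and oxonium ylide formation at the methoxy groups may consume the diazo compound.
- Fallback (carbonyl electrophile instead of carbenoid): it sets out from 2 and returns at 4. Friedel-Crafts hydroxyalkylation of 2 with dimethyl 2-oxomalonate (SnCl4, CH2Cl2, -20 °C) stops after one substitution per ring and gives tetramethyl 2,2'-(2,2',4,4',6,6'-hexamethoxy-[1,1'-biphenyl]-3,3'-diyl)bis(2-hydroxymalonate) F6. Reductive removal of the two tertiary hydroxyl groups alpha to the esters with SmI2 (THF/HMPA, t-BuOH) gives 4; the hydroxyl groups leave as water.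

Step 3.
- What may go wrong: the two rings react independently, so over-bromination of the second ring accompanies the wanted monobromination and conversion has to be kept partial. Bromination at the malonate C-H is a lesser risk.
- Fallback (bromine count fixed on a monomer before the biaryl bond is made): it sets out from 1 and 3 and returns at 5. Excess 1 and 3 with Rh2(OAc)4 give dimethyl 2-(2,4,6-trimethoxyphenyl)malonate F7. N-Iodosuccinimide converts part of F7 to dimethyl 2-(3-iodo-2,4,6-trimethoxyphenyl)malonate F8. The rest is brominated with NBS to dimethyl 2-(3-bromo-2,4,6-trimethoxyphenyl)malonate F9, where the first halogen shuts the ring down, and then iodinated (N-iodosuccinimide, CF3CO2H) to dimethyl 2-(3-bromo-5-iodo-2,4,6-trimethoxyphenyl)malonate F10. A mixed Ullmann coupling of F10 with a threefold excess of F8 (Cu powder, DMF, 140 °C) gives 5. The homodimer of the excess partner is 4, which goes back into step 3.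

Step 6.
- What may go wrong: ether cleavage at the hindered, twisted methoxy groups may stay incomplete, HBr may cause loss or migration of bromine, and the free dodecaphenol may be oxidised by air during isolation.
- Fallback (isolation through a protected derivative): it sets out from 9 and returns at 10. The crude product of the BBr3 reaction is peracetylated (Ac2O, pyridine, DMAP) to 5''-bromo-[1,1':3',1'':3'',1'''-quaterphenyl]-2,2',2'',2''',4,4',4'',4''',6,6',6'',6'''-dodecayl dodecaacetate F11. F11 is stable on silica and separable from under-cleaved or debrominated material. Acid methanolysis (HCl in degassed MeOH, rt) then releases 10.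

Step 1.
- What may go wrong: over-oxidation of the product to oligomers and ring chlorination by the iron salt.
- Fallback (reductive instead of oxidative coupling): it sets out from 1 and returns at 2. Iodination with N-iodosuccinimide gives 2-iodo-1,3,5-trimethoxybenzene F12, and Ullmann homocoupling (Cu powder, DMF, 150 °C) gives 2.

## Further compounds

F1 | step 4 | 3,3'-diiodo-2,2',4,4',6,6'-hexamethoxy-1,1'-biphenyl | COc1cc(OC)c(-c2c(OC)cc(OC)c(I)c2OC)c(OC)c1I
F2 | step 4 | 5-bromo-3,3'-diiodo-2,2',4,4',6,6'-hexamethoxy-1,1'-biphenyl | COc1c(Br)c(OC)c(-c2c(OC)cc(OC)c(I)c2OC)c(OC)c1I
F3 | step 4 | 2,4,6-trimethoxyphenyllithium | COc1cc(OC)c([Li])c(OC)c1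
F4 | step 4 | (2,4,6-trimethoxyphenyl)zinc chloride | COc1cc(OC)c([Zn]Cl)c(OC)c1
F5 | step 4 | 5''-bromo-2,2',2'',2''',4,4',4'',4''',6,6',6'',6'''-dodecamethoxy-1,1':3',1'':3'',1'''-quaterphenyl | COc1cc(OC)c(-c2c(OC)cc(OC)c(-c3c(OC)c(Br)c(OC)c(-c4c(OC)cc(OC)cc4OC)c3OC)c2OC)c(OC)c1
F6 | step 2 | tetramethyl 2,2'-(2,2',4,4',6,6'-hexamethoxy-[1,1'-biphenyl]-3,3'-diyl)bis(2-hydroxymalonate) | COC(=O)C(O)(C(=O)OC)c1c(OC)cc(OC)c(-c2c(OC)cc(OC)c(C(O)(C(=O)OC)C(=O)OC)c2OC)c1OC
F7 | step 3 | dimethyl 2-(2,4,6-trimethoxyphenyl)malonate | COC(=O)C(C(=O)OC)c1c(OC)cc(OC)cc1OC
F8 | step 3 | dimethyl 2-(3-iodo-2,4,6-trimethoxyphenyl)malonate | COC(=O)C(C(=O)OC)c1c(OC)cc(OC)c(I)c1OC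
F9 | step 3 | dimethyl 2-(3-bromo-2,4,6-trimethoxyphenyl)malonate | COC(=O)C(C(=O)OC)c1c(OC)cc(OC)c(Br)c1OC
F10 | step 3 | dimethyl 2-(3-bromo-5-iodo-2,4,6-trimethoxyphenyl)malonate | COC(=O)C(C(=O)OC)c1c(OC)c(I)c(OC)c(Br)c1OC
F11 | step 6 | 5''-bromo-[1,1':3',1'':3'',1'''-quaterphenyl]-2,2',2'',2''',4,4',4'',4''',6,6',6'',6'''-dodecayl dodecaacetate | CC(=O)Oc1cc(OC(C)=O)c(-c2c(OC(C)=O)cc(OC(C)=O)c(-c3c(OC(C)=O)c(Br)c(OC(C)=O)c(-c4c(OC(C)=O)cc(OC(C)=O)cc4OC(C)=O)c3OC(C)=O)c2OC(C)=O)c(OC(C)=O)c1
F12 | step 1 | 2-iodo-1,3,5-trimethoxybenzene | COc1cc(OC)c(I)c(OC)c1
A1 | alternative 1 | 4',4'',6',6''-tetraethoxy-2,2''',4,4''',6,6'''-hexamethoxy-[1,1':3',1'':3'',1'''-quaterphenyl]-2',2''-diol | CCOc1cc(OCC)c(-c2c(OC)cc(OC)cc2OC)c(O)c1-c1c(O)c(-c2c(OC)cc(OC)cc2OC)c(OCC)cc1OCC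
A2 | alternative 1 | 3-ethoxy-4-(2,4,6-trimethoxyphenyl)cyclobut-2-en-1-one | CCOC1=CC(=O)C1c1c(OC)cc(OC)cc1OC
A3 | alternative 1 | 1,4-diethoxybuta-1,3-diyne | CCOC#CC#COCC
A4 | alternative 2 | triply methylene-acetal-bridged bromoquaterphenyl hexamethyl ether (three dibenzo[d,f][1,3]dioxepine rings along the A-B, B-C and C-D bonds) | COc1cc(OC)c2c(c1)OCOc3cc4OCOc5c(Br)c6OCOc7cc(OC)cc(OC)c7-c6c(OC)c5-c4c(OC)c3-2
A5 | alternative 2 | 2-bromo-1-[(3,5-dimethoxyphenoxy)methoxy]-3-({3-[(3,5-dimethoxyphenoxy)methoxy]-5-methoxyphenoxy}methoxy)-5-methoxybenzene | COc1cc(OC)cc(c1)OCOc1cc(OC)cc(c1)OCOc1cc(OC)cc(OCOc2cc(OC)cc(OC)c2)c1Br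
A6 | alternative 3 | doubly di-tert-butylsilylene-bridged bromoquaterphenyl octamethyl ether (two dibenzo[d,f][1,3,2]dioxasilepine rings along the A-B and C-D bonds) | COc1cc2O[Si](C(C)(C)C)(C(C)(C)C)Oc3cc(OC)cc(OC)c3-c2c(OC)c1-c1c(OC)c2c(O[Si](C(C)(C)C)(C(C)(C)C)Oc3cc(OC)cc(OC)c3-2)c(Br)c1OC
A7 | alternative 3 | 3-bromo-2,2',6,6'-tetramethoxybiphenyl-4,4'-diyl bis[di-tert-butyl(2-iodo-3,5-dimethoxyphenoxy)silyl] ether | COc1cc(O[Si](C(C)(C)C)(C(C)(C)C)Oc2cc(OC)cc(OC)c2I)cc(OC)c1-c1c(OC)cc(O[Si](C(C)(C)C)(C(C)(C)C)Oc2cc(OC)cc(OC)c2I)c(Br)c1OC
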